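**Retrosynthetic overview**
- The epoxide is put on last, by face-selective epoxidation of the Z alkene (C13=C14) of a bromo-oxocene.
- Ring C (the eight-membered ether) is closed at the C13–C14 bond by reductive coupling of a C13 methyl ketone with a C14 alkoxy-aldehyde, two carbonyl carbons joined through titanium ketyls.
- The keto aldehyde comes from oxidation of an 8-(2-hydroxyethoxy) 13-ketone.
- Rings A and B, all five ring stereocentres and the C8–O–CH2CH2 ether come from one catalytic enantioselective bromonium polyene cyclisation of farnesylacetone ethylene ketal, in which a ketal oxygen ends the cascade and stays on C8.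
- Ring order: A and B together, then C, then the oxirane.

Atom labels: labdane numbering (C3 = CHBr, C4 = CMe2, C5/C10 = ring fusion, C8 = C(Me)–O, C9 = CH bearing the chain C11–C12–C13(C16 methyl)–C14–C15, C15 = OCH2).

Assumption: (5E,9E)-farnesylacetone is bought geometrically pure (it is the bulk teprenone intermediate), and the (S)-configured bromination catalyst is taken to give the 3R series; the antipodal catalyst is used if the first run shows the opposite sense.

**Step 1**
Reactants: 1 (5E,9E)-farnesylacetone; 2 ethylene glycol
Product: 3 2-methyl-2-[(3E,7E)-4,8,12-trimethyltrideca-3,7,11-trien-1-yl]-1,3-dioxolane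
Conditions: ethylene glycol (3 equiv), pyridinium p-toluenesulfonate (5 mol %), benzene, reflux, Dean–Stark, 12 h
Reagents that add atoms: none
Why: Acid-catalysed ketalisation (dioxolane formation) driven by azeotropic water removal; the weak acid does not isomerise or cyclise the trisubstituted alkenes and no stereocentre is formed.

**Step 2**
Reactants: 3 farnesylacetone ethylene ketal
Product: 5 keto alcohol 4-[(1S,2S,4aS,6R,8aR)-6-bromo-2-(2-hydroxyethoxy)-2,5,5,8a-tetramethyldecahydronaphthalen-1-yl]butan-2-one, via oxocarbenium ion 4 (not isolated)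
Conditions: 1,3-dibromo-5,5-dimethylhydantoin (DBDMH, 0.6 equiv), (S)-3,3'-bis(2,4,6-triisopropylphenyl)-1,1'-binaphthyl-2,2'-diyl N-triflylthiophosphoramide (10 mol %), toluene/CH2Cl2 1:1, −78 °C, 12 h; then THF–H2O, −78 → 0 °C
Reagents that add atoms: 1,3-dibromo-5,5-dimethylhydantoin (O=C1N(Br)C(=O)N(Br)C1(C)C); water (O)
Why: Proposed new method: a catalytic enantioselective bromonium polyene cyclisation in which the chiral Lewis-basic thiophosphoramide delivers Br+ to one face of the terminal alkene (this sets C3 and, through it, the absolute configuration), the (E,E)-triene folds chair–chair with anti addition across each double bond (equatorial C3–Br, trans ring fusion at C5/C10, equatorial chain at C9, axial methyl and equatorial oxygen at C8), and the C8 cation is captured by a dioxolane oxygen, after which the C13–O bond of that oxygen ionises to the nine-membered oxocarbenium ion 4 that water hydrolyses to the C13 ketone and the primary alcohol, so the O–CH2CH2–O unit ends up on C8; the closest known reaction types are the chiral BINOL-thiophosphoramide/DBDMH asymmetric bromocyclisation of aryl-terminated polyenes, ketone- and alcohol-terminated polyene cyclisations to cyclic ethers, and the haloetherification of ene acetals in which an acetal oxygen traps the cation and the oxonium opens to a ring-enlarged oxocarbenium ion.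

**Step 3**
Reactants: 5 keto alcohol
Product: 6 keto aldehyde 2-{[(1S,2S,4aS,6R,8aR)-6-bromo-2,5,5,8a-tetramethyl-1-(3-oxobutyl)decahydronaphthalen-2-yl]oxy}acetaldehyde
Conditions: Dess–Martin periodinane (1.3 equiv), CH2Cl2, 0 °C → rt, 1 h; used crude
Reagents that add atoms: none
Why: Dess–Martin oxidation takes the primary alcohol to the aldehyde under non-basic conditions that leave the ketone, the tertiary ether and the secondary bromide alone; no stereocentre is touched.

**Step 4**
Reactants: 6 keto aldehyde
Product: 7 (3R,5S,8S,9S,10R,13Z)-3-bromo-8,15-epoxylabd-13-ene (trans-decalin fused at C8–C9 to an eight-membered cyclic ether holding the Z C13=C14 alkene)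
Conditions: TiCl3(DME)1.5 (10 equiv), Zn–Cu couple (30 equiv), DME, reflux 3 h (low-valent titanium slurry); then 6 added by syringe pump over 20 h (final 3 mM), reflux 2 h more
Reagents that add atoms: none
Why: Intramolecular McMurry coupling: on low-valent titanium both carbonyl carbons, each normally an electrophile, are reduced to titanium-bound ketyls (carbonyl carbons of reversed polarity) that join to form the C13–C14 bond and are then deoxygenated to the alkene, the eight-membered ring allowing only the Z geometry while the quaternary C8 and the trans-diequatorial C8–O and C9–C11 bonds hold the two chains close; no stereocentre is touched.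

**Step 5**
Reactants: 7 bromo-oxocene
Product: 8 (3R,5S,8S,9S,10R,13S,14R)-3-bromo-8,15:13,14-diepoxylabdane (CNP0311742.1)
Conditions: dimethyldioxirane (1.2 equiv), acetone, −20 → 0 °C
Reagents that add atoms: dimethyldioxirane (CC1(C)OO1)
Why: Electrophilic epoxidation (Prilezhaev type) adds oxygen syn to the only alkene, so the oxirane is cis-fused, and attack is expected on the open face: the axial C8 and C10 methyls force C12 outward (anti to C10) and C15 anti to the C8 methyl, which turns one alkene face toward axial H9 and the C11 methylene and leaves the other face, on the side of the C8 methyl, free, giving 13S,14R.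

**Compound list**
1 | (5E,9E)-farnesylacetone, (5E,9E)-6,10,14-trimethylpentadeca-5,9,13-trien-2-one | CC(C)=CCC/C(C)=C/CC/C(C)=C/CCC(C)=O | starting material
2 | ethylene glycol | OCCO | starting material
3 | 2-methyl-2-[(3E,7E)-4,8,12-trimethyltrideca-3,7,11-trien-1-yl]-1,3-dioxolane | CC(C)=CCC/C(C)=C/CC/C(C)=C/CCC1(C)OCCO1 | intermediate
4 | nine-membered cyclic oxocarbenium ion, C8–O–CH2CH2–O(+)=C13(CH3)–C12–C11–C9 loop on the (3R,5S,8S,9S,10R)-3-bromodecalin | CC1(C)[C@H](Br)CC[C@]2(C)[C@@H]1CC[C@]1(C)OCC[O+]=C(C)CC[C@@H]21 | intermediate
5 | 4-[(1S,2S,4aS,6R,8aR)-6-bromo-2-(2-hydroxyethoxy)-2,5,5,8a-tetramethyldecahydronaphthalen-1-yl]butan-2-one | CC1(C)[C@H](Br)CC[C@]2(C)[C@@H]1CC[C@](C)(OCCO)[C@H]2CCC(C)=O | intermediate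
6 | 2-{[(1S,2S,4aS,6R,8aR)-6-bromo-2,5,5,8a-tetramethyl-1-(3-oxobutyl)decahydronaphthalen-2-yl]oxy}acetaldehyde | CC1(C)[C@H](Br)CC[C@]2(C)[C@@H]1CC[C@](C)(OCC=O)[C@H]2CCC(C)=O | intermediate
7 | (3R,5S,8S,9S,10R,13Z)-3-bromo-8,15-epoxylabd-13-ene | CC1(C)[C@H](Br)CC[C@]2(C)[C@@H]1CC[C@]1(C)OC/C=C(C)\CC[C@@H]21 | intermediate
8 | (3R,5S,8S,9S,10R,13S,14R)-3-bromo-8,15:13,14-diepoxylabdane | CC1(C)[C@H](Br)CC[C@]2(C)[C@@H]1CC[C@]1(C)OC[C@H]3O[C@@]3(C)CC[C@@H]21 | target

**Step count**
Total steps: 5. Longest linear sequence: 5 (from 1).

**Steps most likely to fail**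

Step 2 is the least certain. The transfer of the ketal oxygen to C8 has no direct precedent, the C8 cation may instead lose a proton to give bicyclic alkenes with the ketal intact, and the enantioselectivity of the catalyst is untested on a triene without an aryl terminator. The fallback sets out from 1 and comes back at 6. Ketone 1 itself is cyclised with the same thiophosphoramide and DBDMH, its carbonyl oxygen ending the cascade, to give the tricyclic bromo enol ether F1. Aqueous oxalic acid in THF opens this to the hydroxy ketone F2. Rh2(OAc)4-catalysed O–H insertion of ethyl diazoacetate into the tertiary alcohol gives the ethyl alkoxyacetate F3. LiBH4 in THF reduces ester and ketone to the diol F4, and Dess–Martin periodinane (2.5 equiv) oxidises both alcohols to 6.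

Step 4 may suffer from loss of the β-alkoxy group at the aldehyde ketyl, reduction of the C3 bromide, cleavage of the allylic ether product, or oligomerisation during the slow medium-ring closure. The fallback sets out from 6 and comes back at 7. Double Wittig methylenation (Ph3P=CH2, THF, 0 °C) gives the allyl ether diene F5. Ring-closing metathesis with the second-generation Hoveyda–Grubbs catalyst (10 mol %, toluene, 80 °C, 2 mM) then closes the same Z trisubstituted alkene 7.

Step 5 rests on a conformational argument for the facial preference, and it may be wrong or only weakly selective. The fallback sets out from 7 and comes back at 8, and it inverts the facial sense instead of changing the oxidant. N-bromosuccinimide in aqueous THF puts Br+ on the face that electrophiles prefer, and water opens at the tertiary C13 from the opposite face to give the bromohydrin F6. K2CO3 in methanol then closes the oxirane by SN2 displacement at C14, so the oxygen ends up on the face opposite to that of direct epoxidation, giving 8.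

**Further compounds**
F1 | step 2 | (3R,5S,8S,9S,10R)-3-bromo-8,13-epoxy-14,15-dinorlabd-12-ene (tricyclic bromo enol ether) | CC1(C)[C@H](Br)CC[C@]2(C)[C@@H]1CC[C@]1(C)OC(C)=CC[C@@H]21
F2 | step 2 | 4-[(1S,2S,4aS,6R,8aR)-6-bromo-2-hydroxy-2,5,5,8a-tetramethyldecahydronaphthalen-1-yl]butan-2-one | CC1(C)[C@H](Br)CC[C@]2(C)[C@@H]1CC[C@](C)(O)[C@H]2CCC(C)=O
F3 | step 2 | ethyl 2-{[(1S,2S,4aS,6R,8aR)-6-bromo-2,5,5,8a-tetramethyl-1-(3-oxobutyl)decahydronaphthalen-2-yl]oxy}acetate | CC1(C)[C@H](Br)CC[C@]2(C)[C@@H]1CC[C@](C)(OCC(=O)OCC)[C@H]2CCC(C)=O
F4 | step 2 | 4-[(1S,2S,4aS,6R,8aR)-6-bromo-2-(2-hydroxyethoxy)-2,5,5,8a-tetramethyldecahydronaphthalen-1-yl]butan-2-ol (both carbinol epimers) | CC1(C)[C@H](Br)CC[C@]2(C)[C@@H]1CC[C@](C)(OCCO)[C@H]2CCC(C)O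
F5 | step 4 | (1S,2S,4aS,6R,8aR)-2-(allyloxy)-6-bromo-2,5,5,8a-tetramethyl-1-(3-methylbut-3-en-1-yl)decahydronaphthalene | CC1(C)[C@H](Br)CC[C@]2(C)[C@@H]1CC[C@](C)(OCC=C)[C@H]2CCC(C)=C
F6 | step 5 | (3R,5S,8S,9S,10R,13S,14S)-3,14-dibromo-8,15-epoxylabdan-13-ol | CC1(C)[C@H](Br)CC[C@]2(C)[C@@H]1CC[C@]1(C)OC[C@H](Br)[C@@](C)(O)CC[C@@H]21
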